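In a one-step world the starting material meets a fixed amount of free catalyst and simply decays, so I can tell the flask by counting half-lives.

starting material 0.30 M; partner 0.600 M; free catalyst 1.8 mM; time 20 min

    starting material + free catalyst → catalyst intermediate A (k1 = 11.4 /M/min)
    partner + catalyst intermediate A ⇌ catalyst intermediate B (K2 = 3.10 /M, k2 = 1100 /M/min)
    catalyst intermediate B ⇌ free catalyst + product (K3 = 0.501 M, k3 = 27.0 /min)

- the reaction counts as stopped when no species that holds the starting material changes by six tenths of a point or more over the second half of the time
- run time (flask): 20 min

* the state of affairs at 20 min: stopped, and by what, or still going (no working catalyst is left / the partner has run out first / all of the starting material has reacted / forward and back rates have come level / it is still moving)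
* share of the starting material used up at 20 min
* product at 20 min, in percent of the starting material charged

Which numbers must I know well? The rate constant of the first step and c(free catalyst) multiply into the decay constant, so an error in either goes straight into the count. The rate constant of the second step matters little, because partner takes up catalyst intermediate A at 660 /min, far faster than starting material takes up free catalyst at 3.42 /min. The third step's rate constant and the second step's equilibrium constant enter through the catalyst held in the intermediates: at the start catalyst intermediate B stands to free catalyst as 0.127, and to catalyst intermediate A as 1.9. Counting these three forms, that leaves a free share at the start of 83.7 %.

My quantity is the working half-life, the pseudo-first-order time in which starting material halves with free catalyst held at that share: 40.4 min. The run is shorter, so I expect a flask still moving, at 29.1 % conversion. Product at that conversion would add 0.174 to the ratio of catalyst intermediate B to free catalyst, more than the ratio at the start, so my figure leans high.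

The forecast says it is still moving, with 26.8 % conversion and 26.6 % product, lower than my figure; its grounds include that “the product pulls catalyst back into intermediate B”.

The simulation says it is still moving, with 26.9 % conversion and 26.7 % product. In this flask the first step ran throughout, with the midpoint of its turnover at 8.81 min, while free catalyst went from 81.7 % of the catalyst charged at 2.00 min to 70.7 % at 20.0 min. The half-life of starting material by that step stood at 44 min at 8.80 min, longer than my working half-life, which keeps free catalyst at its share from the start.

In the neighbour flask with 0.075 M of starting material, the free share at the start becomes 95.4 %, the working half-life 35.4 min, and the estimated conversion 32.4 %. The simulation gives 31.6 %.

All constants were set for the occasion; the result is computed.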